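If one run is to be spent on this charge, the choice lies between the tank of summer, the dosing of noon and the single charge of midnight, and the reckoning below compares them by their exposure to substrate.

    substrate + free catalyst ⇌ catalyst intermediate (K1 = 3.9 /M, k1 = 64.7 /M/min)
    catalyst intermediate → free catalyst + target (k2 = 28.9 /min)
    substrate + target → side product (k3 = 0.437 /M/min)
    free catalyst + impurity → spent catalyst (k4 = 1.54 × 10⁵ /M/min)

in all of them: free catalyst 0.71 mol%; impurity 0.10 mM

| flask | substrate | remark | time |
|---|---|---|---|
| summer | 0.10 M | one stirred flow tank at steady state, fed with the mixture as stated, mean residence time 50 min |  |
| noon | 0.10 M (fed, over 50.0 min) | all but substrate at the start; substrate goes in evenly over 50.0 min, the run ends at 50 min | 50 min |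
| midnight | 0.10 M | a closed flask charged with all of it at once and left for 50 min | 50 min |

- the set-up with the highest amount of target at the outlet or at the end, in percent of the substrate put in ("none" if the first two lie within 2 percentage points) (summer / noon / midnight / none)
- amount of target at the outlet or at the end, in percent of the substrate put in, summer
- amount of target at the outlet or at the end, in percent of the substrate put in, noon
- amount of target at the outlet or at the end, in percent of the substrate put in, midnight

- in percentages every species weighs as the substrate in it: one side product counts as two
- the stated concentrations are those of everything mixed, before any reaction; amounts are the same in each set-up
- the feed brings no volume worth counting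
- run time (noon): 50 min

At the charged catalyst the impurity lasts about 0.00915 min, far shorter than the 50 min of a run, so the reckoning gives each set-up 0.610 mM of working catalyst, free and bound together. With a Michaelis constant of 0.703 M and [substrate] taken at 0.0500 M, that catalyst gives a pseudo-first-order working constant of 0.0234 /min. The side step removes target at 0.437 /M/min times [substrate] times [target], so both rates carry [substrate], and they balance at a [target] called the balance level, the working constant over the side-step constant: 0.0536 M, or 53.6% of the charge.

Exposure is the time integral of [substrate], or [substrate] times residence time in the tank. Let x be 0.437 /M/min times exposure: in the closed and dosed flasks target is the balance level times one minus the exponential of minus x, and in the tank it is the balance level times x over one plus x. The first round ignores substrate lost to the side step; the second adds that loss, using half the first-round target in the closed and dosed flasks and the whole figure in the tank.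

For midnight, exposure 177 M·s gives 38.8%; then 150 M·s gives 35.6%. For noon, 105 M·s gives 28.7%; then 96.8 M·s gives 27.1%. For summer, 138 M·s gives 26.9%; then 109 M·s gives 23.7%. By this reckoning midnight collects more exposure than either other set-up, and the choice falls on midnight.

The forecast, a little apart from these figures, reads 24.3% for summer, 28% for noon and 34.7% for midnight, and names midnight: “Batch wins because it has the highest substrate concentration early”.

The simulation gives 24.3% for summer, 27.6% for noon and 35.9% for midnight, so midnight ranks first, its target lower than the reckoned balance level. The neighbouring midnight flask, loaded with 1.2 mol% of free catalyst, has 1.10 mM working, a working constant of 0.0422 /min and a balance level of 0.0966 M. The first round there gives 57.7% and the second 50.8%. That neighbouring flask ends with 51.7% target and 43.3% side product.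

The numbers are made up; the flask was simulated.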